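Readings and results were computed with constants of no real substance; noise was put on by code.

The reading comes at 4.0 h for beta and at 15 h for gamma, a longer time. Gamma's charge of X is smaller than beta's.

the same everywhere: G 0.033 M

| run | X | remark | time |
|---|---|---|---|
| spring | 1.1 µM | run made earlier |  |
| midnight | 3.7 µM | run made earlier |  |
| beta | 3.3 µM |  | 4.0 h |
| gamma | 0.80 µM |  | 15 h |

| run | time / h | E / % | G / % |
|---|---|---|---|
| spring | 0.667 | 7.1 | 93.4 |
| spring | 1.33 | 8.9 | 91.6 |
| spring | 2.00 | 10.9 | 89.5 |
| spring | 2.50 | 11.0 | 87.9 |
| spring | 3.00 | 12.6 | 87.2 |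
| spring | 4.00 | 13.8 | 86.0 |
| midnight | 0.667 | 11.7 | 88.0 |
| midnight | 1.33 | 13.3 | 86.0 |
| midnight | 2.00 | 15.7 | 84.7 |
| midnight | 2.50 | 16.2 | 84.1 |
| midnight | 3.00 | 16.5 | 83.2 |
| midnight | 4.00 | 18.8 | 81.2 |

(scatter of a reading: 0.5 percentage points)

* the winner by amount of E, in percent of the G charged; "neither" if no more than 2 percentage points parts them (beta / gamma / neither)
* how much E is there at the end, in percent of the G charged: beta
* how much E is there at the end, in percent of the G charged: gamma

- the analysis behind the earlier runs scatters by 0.5 percentage points, standard deviation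

Beta takes 13.2 µM·h and gamma 12.0 µM·h of the dose τ, the charged X times the time. Reading E against τ divides the rate of E by the charge of X, which takes the clock out of the comparison. The readings allow this: the spring run at 4.40 µM·h stands at 13.8 %, and the midnight run at 4.92 µM·h stands at 13.3 %, the same within a scatter of 0.5 percentage points.

Both flasks fall between two midnight readings, 16.5 % at 11.1 µM·h and 18.8 % at 14.8 µM·h. A straight line between those readings gives me 17.8 % for beta and 17.1 % for gamma. The gap of 0.75 points is smaller than the margin of 2 points.

The forecast reads: “The two earlier runs fall on one curve when E is plotted against X·t”. It differs slightly from my figures, with 17.9 % for beta and 17.4 % for gamma, and its verdict is neither.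

The flasks give 17.5 % for beta and 17.1 % for gamma, so the verdict is neither.

    G + X → E + X, rate k1*[G]^1.5*[X]/(1 + ([G]/Kh1)^1.5) (4.50 mM, k = 5.33 × 10⁵ /M^1.5/min)
    2 X → D (k = 60100 /M/min)

The neighbour flask is beta charged with 0.020 M of G, with the same X and the same time, so its dose is again 13.2 µM·h. At equal dose I carry E as a concentration, not as a percentage. Beta's 17.5 % of 0.033 M is 5.78 mM, which on the neighbour's charge would be 28.9 %. The neighbour flask gives 26.9 %, which is 5.38 mM of E.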